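**Strategy.** The route rests on building the aryl ring of the ester after the ester bond exists. The hindered 2,6-disubstituted benzoate ring (C1'–C6') on the C6 oxygen of the tetrahydroisochromenone is cut at C1'–C2' and C5'–C6'. Its C1'–C6' edge, the C6' methyl and the carboxyl carbon are a but-2-ynoate. One [4+2] cycloaddition of that ynoate with a ketene-acetal diene, followed by loss of methanol, should deliver the benzene ring with the C2' methoxy group and both protected oxygens (C3', C4') in place. The precursor is the (6S,7S) bicyclic core carrying the C6 but-2-ynoate, a C7 silyl ether and a C3 silyloxymethyl group standing in for the acrylic acid.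

Key step: step 14

Remarks on the chemistry:
- Atom numbers follow the isochromene skeleton (C1, O2, C3, C4, C4a, C5–C8, C8a); primed numbers are the benzoate ring.
- The target is (6S,7S), with the C6 acyloxy oxygen and the C7 hydroxyl cis and the C7 methyl trans to the C6 oxygen. The structures needed no correction.
- The cycloaddition substrate carries its C7 hydroxyl as a triethylsilyl ether. A free tertiary alcohol would protonate the ketene acetal and could invite acyl migration on heating. The cap is installed in step 4, where it also directs the reduction of step 5.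
- Assumption: the sense of induction of the transfer-hydrogenation catalyst on dione 9 is assumed; if the 3R carbinol forms, the enantiomeric ligand is used.

Step 1
Reactants: 1 methyl dimethoxyacetate; 2 ethyl vinyl ether
Product: 5 1,1-dimethoxybutane-2,3-dione, via 1-ethoxyvinyllithium 3 (not isolated), via enol ether ketone 4 (not isolated)
Conditions: 2, t-BuLi, THF, −78 → 0 °C; then 1, −78 °C; then 1 M HCl, 0 °C
Reagents that add atoms: water, O
Why: Acylation of a vinyllithium by an α,α-dialkoxy ester should stop at the ketone because the chelated tetrahedral adduct persists at −78 °C, and dilute acid then hydrolyses the enol ether much faster than the deactivated α-keto acetal (organolithium acylation, then enol ether hydrolysis).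

Step 2
Reactants: 5 1,1-dimethoxybutane-2,3-dione
Product: 6 1,1-dimethoxy-2,3-bis(tert-butyldimethylsilyloxy)buta-1,3-diene
Conditions: TBSOTf (2.4 equiv), Et3N (3 equiv), CH2Cl2, 0 °C → rt; distilled, stored cold
Reagents that add atoms: tert-butyldimethylsilyl trifluoromethanesulfonate, CC(C)(C)[Si](C)(C)OS(=O)(=O)C(F)(F)F
Why: Soft enolisation of a 1,2-dione (silyl triflate and amine, silyl enol ether formation) should take the only α-hydrogens available, those of the methyl group and the acetal C–H, giving the bis(silyloxy) ketene-acetal diene.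

Step 3
Reactants: 7 2-methylcyclohexane-1,3-dione
Product: 8 2-hydroxy-2-methylcyclohexane-1,3-dione
Conditions: dimethyldioxirane, acetone, 0 °C
Reagents that add atoms: dimethyldioxirane, CC1(C)OO1
Why: Electrophilic α-hydroxylation of the enol form of a 2-alkyl-1,3-dione by a dioxirane (enol epoxidation and opening) is a clean route to the tertiary α-hydroxy dione.

Step 4
Reactants: 8 2-hydroxy-2-methylcyclohexane-1,3-dione
Product: 9 2-methyl-2-(triethylsilyloxy)cyclohexane-1,3-dione
Conditions: TESOTf, 2,6-lutidine, CH2Cl2, −78 °C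
Reagents that add atoms: triethylsilyl trifluoromethanesulfonate, CC[Si](CC)(CC)OS(=O)(=O)C(F)(F)F
Why: O-Silylation of the tertiary alcohol with a silyl triflate and a hindered pyridine is fast at low temperature and removes the α-ketol that could otherwise undergo ring contraction.

Step 5
Reactants: 9 2-methyl-2-(triethylsilyloxy)cyclohexane-1,3-dione
Product: 10 (2S,3S)-3-hydroxy-2-methyl-2-(triethylsilyloxy)cyclohexan-1-one
Conditions: RuCl(p-cymene)[(S,S)-TsDPEN] (1 mol %), HCO2H/Et3N (5:2), CH2Cl2, rt
Reagents that add atoms: none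
Why: Noyori–Ikariya transfer hydrogenation should desymmetrise the 2,2-disubstituted 1,3-dione, the catalyst fixing the new carbinol as 3S while hydride delivery anti to the bulky C2 silyloxy group selects the carbonyl that makes C2 S, so the two oxygens end up cis.

Step 6
Reactants: 10 (2S,3S)-3-hydroxy-2-methyl-2-(triethylsilyloxy)cyclohexan-1-one
Product: 11 (2S,3S)-2-methyl-2,3-bis(triethylsilyloxy)cyclohexan-1-one
Conditions: TESOTf, 2,6-lutidine, CH2Cl2, −78 → 0 °C
Reagents that add atoms: triethylsilyl trifluoromethanesulfonate, CC[Si](CC)(CC)OS(=O)(=O)C(F)(F)F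
Why: Silylation of the secondary alcohol under non-basic conditions caps the β-hydroxy ketone before the strong bases of steps 7 and 9, which would otherwise cause retro-aldol cleavage or 1,2-silyl migration.

Step 7
Reactants: 11 (2S,3S)-2-methyl-2,3-bis(triethylsilyloxy)cyclohexan-1-one
Product: 13 (5S,6S)-6-methyl-5,6-bis(triethylsilyloxy)cyclohex-2-en-1-one, via lithium enolate 12 (not isolated)
Conditions: LDA, THF, −78 °C; then N-tert-butylbenzenesulfinimidoyl chloride, −78 °C
Reagents that add atoms: none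
Why: Mukaiyama dehydrogenation: the only possible enolate (the other α-carbon is quaternary) attacks sulfur of the sulfinimidoyl chloride and the adduct eliminates the sulfenamide at low temperature to give the enone.

Step 8
Reactants: 13 (5S,6S)-6-methyl-5,6-bis(triethylsilyloxy)cyclohex-2-en-1-one; 14 tert-butyldimethyl(prop-2-yn-1-yloxy)silane
Product: 17 (5S,6S)-3-[3-(tert-butyldimethylsilyloxy)prop-1-yn-1-yl]-6-methyl-5,6-bis(triethylsilyloxy)-1-(trimethylsilyloxy)cyclohex-1-ene (C3 epimers), via lithium acetylide 15 (not isolated), via alkynylzinc bromide 16 (not isolated)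
Conditions: 14, n-BuLi, THF, −78 °C; ZnBr2, Et2O, 0 °C; then 13, TMSOTf, −40 °C; Et3N, pentane extraction
Reagents that add atoms: trimethylsilyl trifluoromethanesulfonate, C[Si](C)(C)OS(=O)(=O)C(F)(F)F
Why: Silyl-triflate-promoted conjugate addition of an alkynylzinc halide to a cyclic enone places the alkynyl group on the β-carbon and traps the enolate as its silyl ether; the new C3 stereocentre is not controlled and is erased in step 10.

Step 9
Reactants: 17 silyl enol ether from step 8; 18 ethyl formate
Product: 20 (4S,5S)-2-[3-(tert-butyldimethylsilyloxy)prop-1-yn-1-yl]-5-methyl-6-oxo-4,5-bis(triethylsilyloxy)cyclohexane-1-carbaldehyde (chelated hydroxymethylene enol; C2 epimers), via lithium enolate 19 (not isolated)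
Conditions: MeLi, THF, 0 °C; then 18, −78 → 0 °C; aq. NH4Cl
Reagents that add atoms: none
Why: Methyllithium cleaves the trimethylsilyl enol ether to the regiodefined lithium enolate, which undergoes Claisen-type C-formylation with ethyl formate at the only enolisable carbon.

Step 10
Reactants: 20 formyl ketone from step 9
Product: 21 (4S,5S)-2-[3-(tert-butyldimethylsilyloxy)prop-1-yn-1-yl]-5-methyl-6-oxo-4,5-bis(triethylsilyloxy)cyclohex-1-ene-1-carbaldehyde
Conditions: DDQ, 1,4-dioxane, rt
Reagents that add atoms: none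
Why: DDQ dehydrogenation of a 2-(hydroxymethylene) ketone to the 2-formyl enone, helped here by hydride abstraction from the tertiary propargylic C–H; the formyl substituent has no hydrogen to lose, so the double bond can only form inside the ring.

Step 11
Reactants: 21 formyl ynenone from step 10
Product: 23 (6S,7S)-3-[(tert-butyldimethylsilyloxy)methyl]-7-methyl-6,7-bis(triethylsilyloxy)-1,5,6,7-tetrahydro-8H-isochromen-8-one, via hydroxymethyl ynenone 22 (not isolated)
Conditions: NaBH4, CeCl3·7H2O, MeOH, −78 °C; work-up; crude 22, AuCl(PPh3)/AgOTf (2 mol % each), CH2Cl2, rt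
Reagents that add atoms: none
Why: Luche reduction should take the aldehyde in a 1,2 sense in preference to the hindered ketone next to the quaternary carbon, and the new hydroxymethyl group then adds to the gold-activated alkyne by 6-endo-dig hydroalkoxylation because the alkyne carbon remote from the enone (C3) is the conjugate position of the ynenone.

Step 12
Reactants: 23 bicyclic bis(triethylsilyl) ether from step 11
Product: 24 (6S,7S)-3-[(tert-butyldimethylsilyloxy)methyl]-6-hydroxy-7-methyl-7-(triethylsilyloxy)-1,5,6,7-tetrahydro-8H-isochromen-8-one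
Conditions: PPTS (0.2 equiv), MeOH/CH2Cl2, 0 °C
Reagents that add atoms: none
Why: Acid-catalysed methanolysis discriminates silyl ethers by size and substitution, so the secondary triethylsilyl ether should cleave well before the primary tert-butyldimethylsilyl and the tertiary triethylsilyl ethers.

Step 13
Reactants: 24 C6 alcohol from step 12; 25 but-2-ynoic acid
Product: 26 (6S,7S)-3-[(tert-butyldimethylsilyloxy)methyl]-7-methyl-8-oxo-7-(triethylsilyloxy)-5,6,7,8-tetrahydro-1H-isochromen-6-yl but-2-ynoate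
Conditions: DCC, DMAP (0.1 equiv), CH2Cl2, −20 → 0 °C
Reagents that add atoms: none
Why: Steglich esterification: the small, linear ynoic acid should acylate the congested C6 hydroxyl, which is the only free hydroxyl in the molecule, and the low temperature limits DMAP addition to the ynoate.

Step 14
Reactants: 26 but-2-ynoate from step 13; 6 1,1-dimethoxy-2,3-bis(tert-butyldimethylsilyloxy)buta-1,3-diene
Product: 28 (6S,7S)-3-[(tert-butyldimethylsilyloxy)methyl]-7-methyl-8-oxo-7-(triethylsilyloxy)-5,6,7,8-tetrahydro-1H-isochromen-6-yl 3,4-bis(tert-butyldimethylsilyloxy)-2-methoxy-6-methylbenzoate, via cycloadduct 27 (not isolated)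
Conditions: 6 (4 equiv), toluene, 120 °C, sealed tube; then silica gel, CH2Cl2, rt
Reagents that add atoms: none
Why: Normal-electron-demand Diels–Alder reaction followed by aromatisation: diene 6 adds to the ynoate triple bond in a concerted, asynchronous [4+2] event in which its nucleophilic CH2 terminus bonds to the methyl-bearing β-carbon (C5'–C6') and its acetal carbon to the ester-bearing α-carbon (C1'–C2'), and the 1,4-cyclohexadiene 27 then expels methanol across C2'/C5'. The closest known reaction type is the cycloaddition–aromatisation of alkynoates with 1,1-dialkoxy silyloxybutadienes to give polyoxygenated benzoates. The benzene ring closes by intermolecular [4+2] cycloaddition, both ring bonds being made suprafacially in one step. No stereocentre is formed, and C6 and C7 are not at risk under neutral thermal conditions. The step needs regioselectivity, which the matched polarisation of the partners provides (diene CH2 terminus as donor end, ynoate β-carbon as acceptor end). It also needs chemoselectivity, which the substrate secures: the ynoate is the only reactive dienophile because the ring enone is tetrasubstituted and deactivated by O2, the acrylate is still a silyloxymethyl group, and the silylated C7 oxygen offers no proton to the ketene acetal.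

Step 15
Reactants: 28 aryl ester from step 14
Product: 29 (6S,7S)-7-hydroxy-3-(hydroxymethyl)-7-methyl-8-oxo-5,6,7,8-tetrahydro-1H-isochromen-6-yl 3,4-bis(tert-butyldimethylsilyloxy)-2-methoxy-6-methylbenzoate
Conditions: CSA (0.3 equiv), MeOH/CH2Cl2 (1:1), 0 °C → rt
Reagents that add atoms: none
Why: Acid-catalysed methanolysis cleaves alkyl silyl ethers far faster than aryl silyl ethers, so the primary tert-butyldimethylsilyl and tertiary triethylsilyl groups should be removed while both aryl silyl ethers stay.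

Step 16
Reactants: 29 diol from step 15
Product: 30 (6S,7S)-3-formyl-7-hydroxy-7-methyl-8-oxo-5,6,7,8-tetrahydro-1H-isochromen-6-yl 3,4-bis(tert-butyldimethylsilyloxy)-2-methoxy-6-methylbenzoate
Conditions: Dess–Martin periodinane, NaHCO3, CH2Cl2, 0 °C → rt
Reagents that add atoms: none
Why: Dess–Martin oxidation converts the primary allylic alcohol into the aldehyde under buffered, non-basic conditions; the tertiary hydroxyl cannot be oxidised and the catechol is still silylated.

Step 17
Reactants: 30 aldehyde from step 16; 31 (triphenylphosphoranylidene)ketene; 32 2-(trimethylsilyl)ethanol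
Product: 34 2-(trimethylsilyl)ethyl (E)-3-[(6S,7S)-6-{[3,4-bis(tert-butyldimethylsilyloxy)-2-methoxy-6-methylbenzoyl]oxy}-7-hydroxy-7-methyl-8-oxo-5,6,7,8-tetrahydro-1H-isochromen-3-yl]prop-2-enoate, via ester ylide 33 (not isolated)
Conditions: 31, 32, toluene, 60 °C; then 30, rt
Reagents that add atoms: none
Why: Wittig olefination with a stabilised ester ylide, made in the flask by addition of the alcohol to the Bestmann ylide, is neutral and E-selective, so the base-sensitive C6 ester and the α-ketol are not exposed to base.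

Step 18
Reactants: 34 silylethyl ester from step 17
Product: 35 (E)-3-[(6S,7S)-6-[(3,4-dihydroxy-2-methoxy-6-methylbenzoyl)oxy]-7-hydroxy-7-methyl-8-oxo-5,6,7,8-tetrahydro-1H-isochromen-3-yl]prop-2-enoic acid (target)
Conditions: TASF, DMF, 0 °C, degassed; AcOH then pH 4 buffer
Reagents that add atoms: none
Why: Fluoride-mediated desilylation cleaves the two aryl silyl ethers and triggers β-elimination of the 2-(trimethylsilyl)ethyl ester in one operation, the anhydrous weakly basic fluoride source and cold acidic quench being chosen to spare the C6 ester and the catechol.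

**Compound list**

1 | methyl dimethoxyacetate | COC(OC)C(=O)OC | starting material
2 | ethyl vinyl ether | C=COCC | starting material
3 | 1-ethoxyvinyllithium (formed in the flask) | [Li]C(=C)OCC | intermediate
4 | 2-ethoxy-4,4-dimethoxybut-1-en-3-one (formed in the flask) | CCOC(=C)C(=O)C(OC)OC | intermediate
5 | 1,1-dimethoxybutane-2,3-dione | CC(=O)C(=O)C(OC)OC | intermediate
6 | 1,1-dimethoxy-2,3-bis(tert-butyldimethylsilyloxy)buta-1,3-diene | COC(OC)=C(O[Si](C)(C)C(C)(C)C)C(=C)O[Si](C)(C)C(C)(C)C | intermediate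
7 | 2-methylcyclohexane-1,3-dione | CC1C(=O)CCCC1=O | starting material
8 | 2-hydroxy-2-methylcyclohexane-1,3-dione | CC1(O)C(=O)CCCC1=O | intermediate
9 | 2-methyl-2-(triethylsilyloxy)cyclohexane-1,3-dione | CC[Si](CC)(CC)OC1(C)C(=O)CCCC1=O | intermediate
10 | (2S,3S)-3-hydroxy-2-methyl-2-(triethylsilyloxy)cyclohexan-1-one | O[C@H]1CCCC(=O)[C@@]1(C)O[Si](CC)(CC)CC | intermediate
11 | (2S,3S)-2-methyl-2,3-bis(triethylsilyloxy)cyclohexan-1-one | CC[Si](CC)(CC)O[C@H]1CCCC(=O)[C@@]1(C)O[Si](CC)(CC)CC | intermediate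
12 | lithium (5S,6S)-6-methyl-5,6-bis(triethylsilyloxy)cyclohex-1-en-1-olate (formed in the flask) | CC[Si](CC)(CC)O[C@H]1CCC=C(O[Li])[C@@]1(C)O[Si](CC)(CC)CC | intermediate
13 | (5S,6S)-6-methyl-5,6-bis(triethylsilyloxy)cyclohex-2-en-1-one | CC[Si](CC)(CC)O[C@H]1CC=CC(=O)[C@@]1(C)O[Si](CC)(CC)CC | intermediate
14 | tert-butyldimethyl(prop-2-yn-1-yloxy)silane | C#CCO[Si](C)(C)C(C)(C)C | starting material
15 | lithium 3-(tert-butyldimethylsilyloxy)prop-1-yn-1-ide (formed in the flask) | [Li]C#CCO[Si](C)(C)C(C)(C)C | intermediate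
16 | [3-(tert-butyldimethylsilyloxy)prop-1-yn-1-yl]zinc bromide (formed in the flask) | Br[Zn]C#CCO[Si](C)(C)C(C)(C)C | intermediate
17 | (5S,6S)-3-[3-(tert-butyldimethylsilyloxy)prop-1-yn-1-yl]-6-methyl-5,6-bis(triethylsilyloxy)-1-(trimethylsilyloxy)cyclohex-1-ene (C3 epimers) | CC[Si](CC)(CC)O[C@H]1CC(C#CCO[Si](C)(C)C(C)(C)C)C=C(O[Si](C)(C)C)[C@@]1(C)O[Si](CC)(CC)CC | intermediate
18 | ethyl formate | CCOC=O | starting material
19 | lithium (5S,6S)-3-[3-(tert-butyldimethylsilyloxy)prop-1-yn-1-yl]-6-methyl-5,6-bis(triethylsilyloxy)cyclohex-1-en-1-olate (C3 epimers; formed in the flask) | CC[Si](CC)(CC)O[C@H]1CC(C#CCO[Si](C)(C)C(C)(C)C)C=C(O[Li])[C@@]1(C)O[Si](CC)(CC)CC | intermediate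
20 | (4S,5S)-2-[3-(tert-butyldimethylsilyloxy)prop-1-yn-1-yl]-5-methyl-6-oxo-4,5-bis(triethylsilyloxy)cyclohexane-1-carbaldehyde (chelated enol; C2 epimers) | CC[Si](CC)(CC)O[C@H]1CC(C#CCO[Si](C)(C)C(C)(C)C)C(C=O)C(=O)[C@@]1(C)O[Si](CC)(CC)CC | intermediate
21 | (4S,5S)-2-[3-(tert-butyldimethylsilyloxy)prop-1-yn-1-yl]-5-methyl-6-oxo-4,5-bis(triethylsilyloxy)cyclohex-1-ene-1-carbaldehyde | CC[Si](CC)(CC)O[C@H]1CC(C#CCO[Si](C)(C)C(C)(C)C)=C(C=O)C(=O)[C@@]1(C)O[Si](CC)(CC)CC | intermediate
22 | (5S,6S)-3-[3-(tert-butyldimethylsilyloxy)prop-1-yn-1-yl]-2-(hydroxymethyl)-6-methyl-5,6-bis(triethylsilyloxy)cyclohex-2-en-1-one (not purified) | CC[Si](CC)(CC)O[C@H]1CC(C#CCO[Si](C)(C)C(C)(C)C)=C(CO)C(=O)[C@@]1(C)O[Si](CC)(CC)CC | intermediate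
23 | (6S,7S)-3-[(tert-butyldimethylsilyloxy)methyl]-7-methyl-6,7-bis(triethylsilyloxy)-1,5,6,7-tetrahydro-8H-isochromen-8-one | CC[Si](CC)(CC)O[C@H]1CC2=C(COC(CO[Si](C)(C)C(C)(C)C)=C2)C(=O)[C@@]1(C)O[Si](CC)(CC)CC | intermediate
24 | (6S,7S)-3-[(tert-butyldimethylsilyloxy)methyl]-6-hydroxy-7-methyl-7-(triethylsilyloxy)-1,5,6,7-tetrahydro-8H-isochromen-8-one | O[C@H]1CC2=C(COC(CO[Si](C)(C)C(C)(C)C)=C2)C(=O)[C@@]1(C)O[Si](CC)(CC)CC | intermediate
25 | but-2-ynoic acid | CC#CC(=O)O | starting material
26 | (6S,7S)-3-[(tert-butyldimethylsilyloxy)methyl]-7-methyl-8-oxo-7-(triethylsilyloxy)-5,6,7,8-tetrahydro-1H-isochromen-6-yl but-2-ynoate | CC#CC(=O)O[C@H]1CC2=C(COC(CO[Si](C)(C)C(C)(C)C)=C2)C(=O)[C@@]1(C)O[Si](CC)(CC)CC | intermediate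
27 | (6S,7S)-3-[(tert-butyldimethylsilyloxy)methyl]-7-methyl-8-oxo-7-(triethylsilyloxy)-5,6,7,8-tetrahydro-1H-isochromen-6-yl 4,5-bis(tert-butyldimethylsilyloxy)-6,6-dimethoxy-2-methylcyclohexa-1,4-diene-1-carboxylate (formed in the flask) | COC1(OC)C(O[Si](C)(C)C(C)(C)C)=C(O[Si](C)(C)C(C)(C)C)CC(C)=C1C(=O)O[C@H]1CC2=C(COC(CO[Si](C)(C)C(C)(C)C)=C2)C(=O)[C@@]1(C)O[Si](CC)(CC)CC | intermediate
28 | (6S,7S)-3-[(tert-butyldimethylsilyloxy)methyl]-7-methyl-8-oxo-7-(triethylsilyloxy)-5,6,7,8-tetrahydro-1H-isochromen-6-yl 3,4-bis(tert-butyldimethylsilyloxy)-2-methoxy-6-methylbenzoate | COc1c(O[Si](C)(C)C(C)(C)C)c(O[Si](C)(C)C(C)(C)C)cc(C)c1C(=O)O[C@H]1CC2=C(COC(CO[Si](C)(C)C(C)(C)C)=C2)C(=O)[C@@]1(C)O[Si](CC)(CC)CC | intermediate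
29 | (6S,7S)-7-hydroxy-3-(hydroxymethyl)-7-methyl-8-oxo-5,6,7,8-tetrahydro-1H-isochromen-6-yl 3,4-bis(tert-butyldimethylsilyloxy)-2-methoxy-6-methylbenzoate | COc1c(O[Si](C)(C)C(C)(C)C)c(O[Si](C)(C)C(C)(C)C)cc(C)c1C(=O)O[C@H]1CC2=C(COC(CO)=C2)C(=O)[C@@]1(C)O | intermediate
30 | (6S,7S)-3-formyl-7-hydroxy-7-methyl-8-oxo-5,6,7,8-tetrahydro-1H-isochromen-6-yl 3,4-bis(tert-butyldimethylsilyloxy)-2-methoxy-6-methylbenzoate | COc1c(O[Si](C)(C)C(C)(C)C)c(O[Si](C)(C)C(C)(C)C)cc(C)c1C(=O)O[C@H]1CC2=C(COC(C=O)=C2)C(=O)[C@@]1(C)O | intermediate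
31 | (triphenylphosphoranylidene)ketene | O=C=C=P(c1ccccc1)(c1ccccc1)c1ccccc1 | starting material
32 | 2-(trimethylsilyl)ethanol | C[Si](C)(C)CCO | starting material
33 | 2-(trimethylsilyl)ethyl (triphenylphosphoranylidene)acetate (formed in the flask) | C[Si](C)(C)CCOC(=O)C=P(c1ccccc1)(c1ccccc1)c1ccccc1 | intermediate
34 | 2-(trimethylsilyl)ethyl (E)-3-[(6S,7S)-6-{[3,4-bis(tert-butyldimethylsilyloxy)-2-methoxy-6-methylbenzoyl]oxy}-7-hydroxy-7-methyl-8-oxo-5,6,7,8-tetrahydro-1H-isochromen-3-yl]prop-2-enoate | COc1c(O[Si](C)(C)C(C)(C)C)c(O[Si](C)(C)C(C)(C)C)cc(C)c1C(=O)O[C@H]1CC2=C(COC(/C=C/C(=O)OCC[Si](C)(C)C)=C2)C(=O)[C@@]1(C)O | intermediate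
35 | (E)-3-[(6S,7S)-6-[(3,4-dihydroxy-2-methoxy-6-methylbenzoyl)oxy]-7-hydroxy-7-methyl-8-oxo-5,6,7,8-tetrahydro-1H-isochromen-3-yl]prop-2-enoic acid | COc1c(O)c(O)cc(C)c1C(=O)O[C@H]1CC2=C(COC(/C=C/C(=O)O)=C2)C(=O)[C@@]1(C)O | target

**Step count.** Total: 18 steps. Longest linear sequence: 16 steps (steps 3–18, from 2-methylcyclohexane-1,3-dione); the diene branch (steps 1–2) joins at step 14.

**Steps most likely to fail**

Step 14. The ketene-acetal diene may decompose or lose its silyl groups faster than it adds to the internal, β-methyl-substituted ynoate, so that the core is recovered or degraded on prolonged heating. In the fallback the arene is made away from the core and the ester bond is formed last. Acid 25 is O-benzylated (BnBr, K2CO3, DMF) to benzyl but-2-ynoate F1. This simple ester tolerates more forcing heating with diene 6 and should give, through the cycloadduct F2 and loss of methanol, benzyl 3,4-bis(tert-butyldimethylsilyloxy)-2-methoxy-6-methylbenzoate F3. Hydrogenolysis (H2, Pd/C, EtOAc) gives 3,4-bis(tert-butyldimethylsilyloxy)-2-methoxy-6-methylbenzoic acid F4, which 1-chloro-N,N,2-trimethylprop-1-en-1-amine converts under neutral conditions into the acid chloride F5. Acylation of alcohol 24 with F5 (Et3N, DMAP, toluene, 60 °C) rejoins the route at 28.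

Step 8. Transfer of the alkynyl group to the hindered enone may be slow, and the silyl triflate may meanwhile cleave or scramble the triethylsilyl ethers. The fallback reverses the order of the two carbon–carbon bond formations so that the acceptor is a doubly activated alkene. It sets out from ketone 11: Claisen formylation (NaH, ethyl formate 18, THF) gives (3S,4S)-3-methyl-2-oxo-3,4-bis(triethylsilyloxy)cyclohexane-1-carbaldehyde F6, and DDQ in dioxane gives the 2-formyl enone (4S,5S)-5-methyl-6-oxo-4,5-bis(triethylsilyloxy)cyclohex-1-ene-1-carbaldehyde F7, used at once. The alkynylalane [3-(tert-butyldimethylsilyloxy)prop-1-yn-1-yl]dimethylaluminium F8 (from acetylide 15 and Me2AlCl) then adds in a 1,4 sense to the s-cis enal unit of F7. Work-up gives formyl ketone 20, where the route resumes at step 10.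

Step 18. Fluoride may act as a base, causing loss of the C6 benzoate through the extended enolate at C5, rearrangement of the α-ketol, or air oxidation of the catecholate. The fallback releases the acid under acidic conditions and the phenols with acidic fluoride. It sets out from aldehyde 30: Wittig reaction with tert-butyl (triphenylphosphoranylidene)acetate (CH2Cl2, rt) gives the tert-butyl (E)-acrylate F9, and TFA/CH2Cl2 at 0 °C cleaves the tert-butyl ester to the acrylic acid F10 with both aryl silyl ethers intact. HF·pyridine in THF then removes the two aryl silyl groups and arrives at target 35.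

**Further compounds**

F1 | step 14 | benzyl but-2-ynoate | CC#CC(=O)OCc1ccccc1
F2 | step 14 | benzyl 4,5-bis(tert-butyldimethylsilyloxy)-6,6-dimethoxy-2-methylcyclohexa-1,4-diene-1-carboxylate | COC1(OC)C(O[Si](C)(C)C(C)(C)C)=C(O[Si](C)(C)C(C)(C)C)CC(C)=C1C(=O)OCc1ccccc1
F3 | step 14 | benzyl 3,4-bis(tert-butyldimethylsilyloxy)-2-methoxy-6-methylbenzoate | COc1c(O[Si](C)(C)C(C)(C)C)c(O[Si](C)(C)C(C)(C)C)cc(C)c1C(=O)OCc1ccccc1
F4 | step 14 | 3,4-bis(tert-butyldimethylsilyloxy)-2-methoxy-6-methylbenzoic acid | COc1c(O[Si](C)(C)C(C)(C)C)c(O[Si](C)(C)C(C)(C)C)cc(C)c1C(=O)O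
F5 | step 14 | 3,4-bis(tert-butyldimethylsilyloxy)-2-methoxy-6-methylbenzoyl chloride | COc1c(O[Si](C)(C)C(C)(C)C)c(O[Si](C)(C)C(C)(C)C)cc(C)c1C(Cl)=O
F6 | step 8 | (3S,4S)-3-methyl-2-oxo-3,4-bis(triethylsilyloxy)cyclohexane-1-carbaldehyde (chelated enol) | CC[Si](CC)(CC)O[C@H]1CCC(C=O)C(=O)[C@@]1(C)O[Si](CC)(CC)CC
F7 | step 8 | (4S,5S)-5-methyl-6-oxo-4,5-bis(triethylsilyloxy)cyclohex-1-ene-1-carbaldehyde | CC[Si](CC)(CC)O[C@H]1CC=C(C=O)C(=O)[C@@]1(C)O[Si](CC)(CC)CC
F8 | step 8 | [3-(tert-butyldimethylsilyloxy)prop-1-yn-1-yl]dimethylaluminium | C[Al](C)C#CCO[Si](C)(C)C(C)(C)C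
F9 | step 18 | tert-butyl (E)-3-[(6S,7S)-6-{[3,4-bis(tert-butyldimethylsilyloxy)-2-methoxy-6-methylbenzoyl]oxy}-7-hydroxy-7-methyl-8-oxo-5,6,7,8-tetrahydro-1H-isochromen-3-yl]prop-2-enoate | COc1c(O[Si](C)(C)C(C)(C)C)c(O[Si](C)(C)C(C)(C)C)cc(C)c1C(=O)O[C@H]1CC2=C(COC(/C=C/C(=O)OC(C)(C)C)=C2)C(=O)[C@@]1(C)O
F10 | step 18 | (E)-3-[(6S,7S)-6-{[3,4-bis(tert-butyldimethylsilyloxy)-2-methoxy-6-methylbenzoyl]oxy}-7-hydroxy-7-methyl-8-oxo-5,6,7,8-tetrahydro-1H-isochromen-3-yl]prop-2-enoic acid | COc1c(O[Si](C)(C)C(C)(C)C)c(O[Si](C)(C)C(C)(C)C)cc(C)c1C(=O)O[C@H]1CC2=C(COC(/C=C/C(=O)O)=C2)C(=O)[C@@]1(C)O
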